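If each step down the chain cost one E, a flask could be judged by its E per L before any clock was read, and that was where I started.

| flask | L | E | X | remark | time |
|---|---|---|---|---|---|
| dusk | 0.061 M | 0.70 M | 2 M | run made earlier |  |
| winter | 0.68 M | 0.70 M | 2 M | run made earlier |  |
| alder | 0.12 M | 0.700 M | 2.00 M |  | 6.0 min |
| oak | 0.30 M | 0.700 M | 2.00 M |  | 6.0 min |
| birch | 1.0 M | 0.700 M | 2.00 M |  | 6.0 min |

- dusk (time / min: J / %, Z / %): 1.33: 24, 7; 2.50: 24, 11; 4.00: 22, 15; 5.00: 22, 15; 6.00: 17, 13
- winter (time / min: J / %, Z / %): 0.500: 14, 0; 1.50: 19, 4; 3.00: 20, 10; 4.00: 23, 8; 6.00: 17, 11

(readings scatter by 1.5 percentage points)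

- "hardly changes" means that all values lie within two and a half points (for a concentration: within two and a half percent of the largest)

- share of J in all that became J or Z or Q or G for alder, oak, birch, in this order
- the shape of the row from first to last (rises, then falls / hardly changes / rises all the way / falls, then rises / falls all the way)

I called b the E charged per L charged; birch has b = 0.700, oak 2.33 and alder 5.83. I supposed that L went to J and J onward, one E per step, so any L that had left had cost at least one E. With birch's b below one, E was, on that supposition, the limiting reagent of the pair L and E there, and the converted part c of birch, the share of its charged L that had reacted, could not pass 70.0%.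

For the rate I took the symmetric case as zero: equal first-order steps of rate constant k from L to J to Z and onward, where J peaks at the reciprocal of k and Z at twice that time. Dusk read Z highest between 4.00 min and 5.00 min, giving k = 0.444 /min and, for alder, c = 93.0%. With J at 17% in dusk, my first estimate of alder's share was 18.3%.

For birch I borrowed winter's J of 17% and Z of 11%, at one and two E, and let the whole budget go by 6.0 min. I guessed two E for each converted L that was neither J nor Z, which made 15.5% of the L charged, so I put birch at c = 43.5% and its share at 39.1%.

The weak link was k, since equal steps were my assumption. Winter's first reading, 14% of J at 0.500 min, counted as the whole of what L had lost by then, gave a more direct k = 0.302 /min, lower than before, and, with E held at its charge, c = 83.6%. I then took k as proportional to E, the pseudo-first-order case, and at two E per converted L I put the average E below its charge by the fraction c/b. So I put alder at c = 78.8% and oak at 68.7%. Keeping dusk's J for alder and oak and winter's J for birch, I committed to 21.6%, 24.7% and 39.1%, a rising row.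

The forecast was 50%, 50% and 50%, and it said “the row hardly changes”.

The flask gave 24.5%, 28.6% and 37.0%; the row rises all the way.

    L + E ⇌ X + J (K = 190, k = 0.00760 /M/s)
    J + E ⇌ X + Z (K = 63.0, k = 0.00830 /M/s)
    Z + E ⇌ X + Q (K = 5.10, k = 0.0120 /M/s)
    J ⇌ G (K = 1.50, k = 0.00480 /s)
    X → D (k = 0.0170 /s)

At 6.00 min birch still held 8.2% of its E and 51% of its L. Its b therefore shows 0.643 E spent per L charged, or 1.31 per converted L. Oak, with b = 2.33, kept 49% of its E unbound and 26% of its L, which is 1.63 E per converted L.

The numbers in the tables stem from a simulated flask on assumed constants, and the scatter is random.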